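The numbers in the tables are simulated with constants of no real substance, noise included.

The vessel is closed, stirred and held at one temperature, so nothing enters after the charge, and the amounts charged are what I reason from.

| flask | substrate | reagent | free catalyst | remark | time |
|---|---|---|---|---|---|
| spring | 0.55 M | 0.84 M | 26 mM | run made earlier |  |
| winter | 2 M | 0.84 M | 26 mM | run made earlier |  |
| summer | 0.80 M | 0.84 M | 43 mM | run made earlier |  |
| teal | 2.5 M | 0.840 M | 100 mM |  | 5.0 d |
| red | 0.80 M | 0.840 M | 26 mM |  | 5.0 d |

| run | time / d | product / % |
|---|---|---|
| spring | 1.25 | 82.7 |
| spring | 2.50 | 97.9 |
| spring | 4.00 | 99.0 |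
| spring | 5.00 | 100.5 |
| winter | 1.25 | 39.1 |
| winter | 2.50 | 42.2 |
| winter | 4.00 | 42.9 |
| winter | 5.00 | 41.3 |
| summer | 0.417 | 53.9 |
| summer | 0.833 | 76.6 |
| summer | 2.00 | 93.8 |
| summer | 5.00 | 99.4 |

(standard deviation of a reading: 0.5 percentage points)

- steps under discussion: catalyst intermediate C <-> catalyst intermediate D; catalyst intermediate D -> free catalyst + product; catalyst intermediate B -> released group + catalyst intermediate C; reagent + free catalyst <-> catalyst intermediate A; substrate + catalyst intermediate A -> catalyst intermediate B

* the flask that ends with the higher amount of product, in percent of the substrate charged, or "neither" when 2 percentage points or less lies between them (teal / red / neither)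
* final product, as a percentage of the substrate charged, in teal
* final product, as a percentage of the substrate charged, in red

I start with the winter run because it stops early: from 2.50 d on, its product reads 42.2%, 42.9% and 41.3% of the substrate charged, with no upward trend. The bench rule for such a plateau is to divide the reagent charged by the substrate charged:

winter: 0.84 M / 2 M = 42.0%

teal: 0.840 M / 2.5 M = 33.6%

red: 0.840 M / 0.80 M = 105%

I call this ratio, [reagent] over [substrate] at the charge, the reagent ceiling. Below 100%, reagent is the limiting reagent, and on the winter evidence product levels off at that share. The three winter readings from 2.50 d on lie on either side of its ceiling, so I read that ceiling as the level of the winter run, within the scatter of the readings.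

Teal holds more catalyst than winter, 100 mM against 26 mM, and runs for twice the time after which winter showed no further rise. So I expect teal to stand at its ceiling by the end.

Red is where the rule stops working, because its ratio is above 100%. By the charge, reagent is then not the limit in red, and the ratio says nothing about time. For that I turn to the summer run, which has red's substrate but 43 mM of catalyst: it read 93.8% at 2.00 d and 99.4% at 5.00 d. Red has less catalyst, so its last points are the ones to watch.

The forecast puts red higher, with teal at 33.6% (32.8% to 34.3%) and red at 98.3% (96.5% to 99.7%), holding that reagent is “consumed stoichiometrically and caps the product”. My ceiling gives the same teal figure; for red it gives no figure, so I take the forecast's.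

The simulation gives red as the higher flask, with teal at 33.6% and red at 97.0%, both inside the forecast's ranges.

    catalyst intermediate C ⇌ catalyst intermediate D (K = 23.0, k = 0.00730 /s)
    catalyst intermediate D → free catalyst + product (k = 0.0540 /s)
    catalyst intermediate B → released group + catalyst intermediate C (k = 0.00160 /s)
    reagent + free catalyst ⇌ catalyst intermediate A (K = 1.70 /M, k = 0.00210 /M/s)
    substrate + catalyst intermediate A → catalyst intermediate B (k = 0.00190 /M/s)

In teal, the step from reagent + free catalyst to catalyst intermediate A has 99.5% of its turnover behind it at 0.500 d, and half of the turnover from catalyst intermediate C to catalyst intermediate D is done by 0.107 d, far earlier than the 5.0 d of the run. Teal's reagent stands at 0% of its charge at 2.50 d, and its product stands at 33.6% then and 33.6% at 5.00 d, which is its ceiling of 33.6%. A neighbour flask, teal with 0.34 M of reagent, has a ceiling of 13.6% and ends with 13.6% of its substrate as product.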